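**Retrosynthetic overview**
- The target is a 5,6,7,8-tetramethoxyflavone with a free 3'-OH on ring B. It is traced back to the benzyl-protected 5,7-dihydroxy-6,8-dimethoxyflavone, which needs only double O-methylation and hydrogenolysis.
- The strategy rests on ring A: C5 and C7 are at the oxidation level of carbonyl carbons, while C6 and C8 are methoxy-bearing carbons that can each come from an OCH2 group. Ring A is therefore cut at C7–C8 and C5–C6 into methyl methoxyacetate (C6, C7) and a ring C 4-pyranone that carries CH2OMe (the future C8) next to a methyl ester (the future C5).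
- The pyranone (ring C) comes from C-acylation of methyl 4-methoxyacetoacetate with the ring B arylpropiolyl chloride, followed by 6-endo oxa-Michael closure.
- The ring B iodide is made from 2,6-dimethoxyphenol by benzylation, double iodination, a single iodine–lithium exchange with hydroxylation, and methylation. The symmetry of the diiodide fixes the position of the protected 3'-oxygen.
- Order of ring construction: ring B (purchased arene), then ring C, then ring A.

Key step: step 8

**Route**

Step 1
Reactants: 1 2,6-dimethoxyphenol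
Product: 2 2-(benzyloxy)-1,3-dimethoxybenzene
Conditions: BnBr, K2CO3, DMF, 60 °C
Reagents that add atoms: benzyl bromide, BrCc1ccccc1
Why: Williamson ether synthesis, in which the phenoxide displaces bromide from the benzylic carbon; the flanking methoxy groups slow but do not prevent the SN2 step.

Step 2
Reactants: 2 2-(benzyloxy)-1,3-dimethoxybenzene
Product: 3 3-(benzyloxy)-1,5-diiodo-2,4-dimethoxybenzene
Conditions: N-iodosuccinimide (2.4 equiv), CF3CO2H (0.5 equiv), MeCN, rt to 45 °C, dark
Reagents that add atoms: N-iodosuccinimide, O=C1CCC(=O)N1I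
Why: Twofold electrophilic aromatic iodination, in which each iodine enters ortho to one methoxy group and para to the other, while the position para to the twisted central benzyloxy group is not activated, so the symmetric 1,5-diiodide should form.

Step 3
Reactants: 3 3-(benzyloxy)-1,5-diiodo-2,4-dimethoxybenzene
Product: 6 3-(benzyloxy)-5-iodo-2,4-dimethoxyphenol, via aryllithium 4 (not isolated), via lithium aryltrimethoxyborate 5 (not isolated)
Conditions: n-BuLi (1.0 equiv), THF, −78 °C; B(OMe)3, −78 °C to rt; then AcOH, 30% H2O2, 0 °C to rt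
Reagents that add atoms: hydrogen peroxide, OO (oxygen of the phenol); n-butyllithium, [Li]CCCC, and trimethyl borate, COB(OC)OC (atoms in 4 and 5 only)
Why: Iodine–lithium exchange with one equivalent of n-BuLi, borylation and oxidative C–B to C–O conversion; the two iodines are equivalent by symmetry, so a single exchange can give only one phenol, and the acidic oxidation keeps the phenol from being butylated by the 1-iodobutane formed.

Step 4
Reactants: 6 3-(benzyloxy)-5-iodo-2,4-dimethoxyphenol
Product: 7 3-(benzyloxy)-1-iodo-2,4,5-trimethoxybenzene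
Conditions: MeI, K2CO3, DMF, rt to 40 °C
Reagents that add atoms: iodomethane, CI
Why: Williamson O-methylation of the phenoxide, which completes the ring B pattern with iodine at the future C1' and the benzyloxy group at C3'.

Step 5
Reactants: 7 3-(benzyloxy)-1-iodo-2,4,5-trimethoxybenzene; 8 propiolic acid
Product: 9 3-[3-(benzyloxy)-2,4,5-trimethoxyphenyl]prop-2-ynoic acid
Conditions: PdCl2(PPh3)2 (5 mol %), 1,4-bis(diphenylphosphino)butane (10 mol %), DBU (2.5 equiv), DMSO, rt; then aq. HCl
Reagents that add atoms: none
Why: Copper-free Sonogashira-type coupling of the aryl iodide with the terminal alkyne of propiolic acid, run at room temperature so that the propiolate should not decarboxylate.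

Step 6
Reactants: 9 3-[3-(benzyloxy)-2,4,5-trimethoxyphenyl]prop-2-ynoic acid
Product: 10 3-[3-(benzyloxy)-2,4,5-trimethoxyphenyl]prop-2-ynoyl chloride
Conditions: (COCl)2, DMF (cat.), CH2Cl2, 0 °C to rt; concentrate and use crude
Reagents that add atoms: oxalyl chloride, O=C(Cl)C(Cl)=O
Why: Acid chloride formation through the Vilsmeier-type chloroiminium catalyst, kept cold and short so that HCl should not add across the electron-rich alkyne.

Step 7
Reactants: 10 3-[3-(benzyloxy)-2,4,5-trimethoxyphenyl]prop-2-ynoyl chloride; 11 methyl 4-methoxy-3-oxobutanoate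
Product: 13 methyl 6-[3-(benzyloxy)-2,4,5-trimethoxyphenyl]-2-(methoxymethyl)-4-oxo-4H-pyran-3-carboxylate, via ynone tricarbonyl 12 (not isolated)
Conditions: MgCl2, pyridine, CH2Cl2, 0 °C to rt; aq. HCl wash; crude telescoped, K2CO3 (0.2 equiv), MeCN, rt
Reagents that add atoms: none
Why: Rathke-type C-acylation of the chelated magnesium enolate of the β-keto ester by the acid chloride gives the enolised tricarbonyl, whose ketone enol oxygen then adds 6-endo-dig to the aryl ynone (oxa-Michael), placing the ester at C3 and the methoxymethyl group at C2 of the 4-pyranone.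

Step 8
Reactants: 13 methyl 6-[3-(benzyloxy)-2,4,5-trimethoxyphenyl]-2-(methoxymethyl)-4-oxo-4H-pyran-3-carboxylate; 14 methyl methoxyacetate
Product: 16 2-[3-(benzyloxy)-2,4,5-trimethoxyphenyl]-5,7-dihydroxy-6,8-dimethoxy-4H-chromen-4-one, via acylated pyranone 15 (not isolated)
Conditions: LiN(SiMe3)2 (1.1 equiv), THF, −78 °C; 14 (1.3 equiv), −78 to 0 °C; LiN(SiMe3)2 (3.0 equiv), 0 °C to rt; then cold dilute HCl
Reagents that add atoms: none
Why: Proposed new method: one equivalent of LiN(SiMe3)2 removes a hydrogen from the CH2OMe carbon of 13 (the future C8, acidified vinylogously by the C4 ketone and the C3 ester), and because no free amide base remains when ester 14 is added, the stabilised carbanion should undergo crossed Claisen acylation on the lithium-chelated α-methoxy ester (C7–C8) instead of 14 being enolised, with the released LiOMe deprotonating ketone 15 and pulling the equilibrium forward. The further LiN(SiMe3)2 should then generate the C6,C8-dianion of 15, whose terminal C6 carbanion attacks the neighbouring ester carbon (C5) in a 6-exo-trig Dieckmann closure (C5–C6), and loss of methoxide with tautomerisation delivers ring A as the 5,7-bisphenoxide. The closest known reaction types are the acylation of ortho-toluate and homophthalate carbanions with esters followed by Dieckmann aromatisation to naphthalene-1,3-diols, and the γ-deprotonation and acylation of 2-alkyl-4-pyranones; running both condensations in one flask on a 4-pyranone-3-carboxylate is the untested part. No stereocentre is formed. The step needs C-cyclisation through C6 rather than O-cyclisation of the C7 enolate oxygen to a fused lactone, and it needs the pyranone to stay intact: the dianion reacts at its terminal carbon, lactone formation is reversible under methoxide whereas aromatisation is not, and the base is non-nucleophilic while the substrate stays anionic and so resists conjugate ring-opening. Because ring A carries OH at C5 and C7 and OMe at C6 and C8, opening and reclosure of the chromone on acidic work-up would return the same compound.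

Step 9
Reactants: 16 2-[3-(benzyloxy)-2,4,5-trimethoxyphenyl]-5,7-dihydroxy-6,8-dimethoxy-4H-chromen-4-one
Product: 17 2-[3-(benzyloxy)-2,4,5-trimethoxyphenyl]-5,6,7,8-tetramethoxy-4H-chromen-4-one
Conditions: Me2SO4 (excess), K2CO3 (excess), acetone, reflux, prolonged
Reagents that add atoms: dimethyl sulfate, COS(=O)(=O)OC
Why: Williamson-type O-methylation of both phenols, in which the 7-OH reacts readily and the hydrogen-bonded 5-OH should follow under excess reagent and prolonged reflux.

Step 10
Reactants: 17 2-[3-(benzyloxy)-2,4,5-trimethoxyphenyl]-5,6,7,8-tetramethoxy-4H-chromen-4-one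
Product: 18 Agehoustin C, 2-(3-hydroxy-2,4,5-trimethoxyphenyl)-5,6,7,8-tetramethoxy-4H-chromen-4-one
Conditions: H2 (1 atm), 10% Pd/C, EtOAc–MeOH, rt
Reagents that add atoms: none
Why: Catalytic hydrogenolysis of the benzyl aryl ether; the methyl ethers and the chromone C2=C3 bond should be inert at one atmosphere and room temperature if the reaction is stopped at full conversion.

**Compound list**
1 | 2,6-dimethoxyphenol | COc1cccc(OC)c1O | starting material
2 | 2-(benzyloxy)-1,3-dimethoxybenzene | COc1cccc(OC)c1OCc1ccccc1 | intermediate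
3 | 3-(benzyloxy)-1,5-diiodo-2,4-dimethoxybenzene | COc1c(I)cc(I)c(OC)c1OCc1ccccc1 | intermediate
4 | [3-(benzyloxy)-5-iodo-2,4-dimethoxyphenyl]lithium | [Li]c1cc(I)c(OC)c(OCc2ccccc2)c1OC | intermediate (not isolated)
5 | lithium [3-(benzyloxy)-5-iodo-2,4-dimethoxyphenyl]trimethoxyborate | [Li+].CO[B-](OC)(OC)c1cc(I)c(OC)c(OCc2ccccc2)c1OC | intermediate (not isolated)
6 | 3-(benzyloxy)-5-iodo-2,4-dimethoxyphenol | Oc1cc(I)c(OC)c(OCc2ccccc2)c1OC | intermediate
7 | 3-(benzyloxy)-1-iodo-2,4,5-trimethoxybenzene | COc1cc(I)c(OC)c(OCc2ccccc2)c1OC | intermediate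
8 | propiolic acid (prop-2-ynoic acid) | C#CC(=O)O | starting material
9 | 3-[3-(benzyloxy)-2,4,5-trimethoxyphenyl]prop-2-ynoic acid | OC(=O)C#Cc1cc(OC)c(OC)c(OCc2ccccc2)c1OC | intermediate
10 | 3-[3-(benzyloxy)-2,4,5-trimethoxyphenyl]prop-2-ynoyl chloride | ClC(=O)C#Cc1cc(OC)c(OC)c(OCc2ccccc2)c1OC | intermediate
11 | methyl 4-methoxy-3-oxobutanoate (methyl 4-methoxyacetoacetate) | COCC(=O)CC(=O)OC | starting material
12 | methyl 5-[3-(benzyloxy)-2,4,5-trimethoxyphenyl]-2-(methoxyacetyl)-3-oxopent-4-ynoate (enolised) | COCC(=O)C(C(=O)OC)C(=O)C#Cc1cc(OC)c(OC)c(OCc2ccccc2)c1OC | intermediate (not isolated)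
13 | methyl 6-[3-(benzyloxy)-2,4,5-trimethoxyphenyl]-2-(methoxymethyl)-4-oxo-4H-pyran-3-carboxylate | COCc1oc(-c2cc(OC)c(OC)c(OCc3ccccc3)c2OC)cc(=O)c1C(=O)OC | intermediate
14 | methyl methoxyacetate | COCC(=O)OC | starting material
15 | methyl 6-[3-(benzyloxy)-2,4,5-trimethoxyphenyl]-2-(1,3-dimethoxy-2-oxopropyl)-4-oxo-4H-pyran-3-carboxylate (racemic, present as its enolate) | COCC(=O)C(OC)c1oc(-c2cc(OC)c(OC)c(OCc3ccccc3)c2OC)cc(=O)c1C(=O)OC | intermediate (not isolated)
16 | 2-[3-(benzyloxy)-2,4,5-trimethoxyphenyl]-5,7-dihydroxy-6,8-dimethoxy-4H-chromen-4-one | COc1cc(-c2cc(=O)c3c(O)c(OC)c(O)c(OC)c3o2)c(OC)c(OCc2ccccc2)c1OC | intermediate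
17 | 2-[3-(benzyloxy)-2,4,5-trimethoxyphenyl]-5,6,7,8-tetramethoxy-4H-chromen-4-one | COc1cc(-c2cc(=O)c3c(OC)c(OC)c(OC)c(OC)c3o2)c(OC)c(OCc2ccccc2)c1OC | intermediate
18 | Agehoustin C, 2-(3-hydroxy-2,4,5-trimethoxyphenyl)-5,6,7,8-tetramethoxy-4H-chromen-4-one | COc1cc(-c2cc(=O)c3c(OC)c(OC)c(OC)c(OC)c3o2)c(OC)c(O)c1OC | target

**Step count**
Total steps: 10. Longest linear sequence: 10 steps, from 2,6-dimethoxyphenol (1) to Agehoustin C (18).

**Steps most likely to fail**

1. Step 8 (Claisen–Dieckmann annulation). The pyranone carbanion may acylate too slowly, so that ester 14 is enolised and self-condenses. The side-chain enolate may close through oxygen to a fused lactone and stay there. Methoxide may open the pyranone by conjugate addition. The fallback builds ring A from a ready-made arene by Baker–Venkataraman chemistry; it sets out from iodide 7 and returns to the route at 17. Iodine–magnesium exchange on 7 (i-PrMgCl·LiCl, THF, −20 to 0 °C) and quenching with CO2 should give 3-(benzyloxy)-2,4,5-trimethoxybenzoic acid F1. Oxalyl chloride with catalytic DMF converts it into 3-(benzyloxy)-2,4,5-trimethoxybenzoyl chloride F2. Acylation of purchased 1-(2-hydroxy-3,4,5,6-tetramethoxyphenyl)ethanone (CC(=O)c1c(O)c(OC)c(OC)c(OC)c1OC) with F2 in pyridine with DMAP gives 2-acetyl-3,4,5,6-tetramethoxyphenyl 3-(benzyloxy)-2,4,5-trimethoxybenzoate F3. KOH in pyridine at 50 °C effects the O-to-C acyl shift to 1-[3-(benzyloxy)-2,4,5-trimethoxyphenyl]-3-(2-hydroxy-3,4,5,6-tetramethoxyphenyl)propane-1,3-dione F4. Cyclodehydration with catalytic TsOH in toluene at 90 °C should give 17, after which step 10 follows unchanged.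

2. Step 7 (acylation and pyranone closure). The alkynoyl chloride may be consumed by conjugate addition of chloride or pyridine, the enolate may be acylated on oxygen, or the enol may close in the 5-exo mode. The fallback replaces the ynone by a β-chlorovinyl ketone, so that ring closure is an addition–elimination that can only give the six-membered ring; it sets out from acid 9 and returns at 13. Hydrochlorination of 9 (LiCl, AcOH, 90 °C, anti addition) should give (Z)-3-[3-(benzyloxy)-2,4,5-trimethoxyphenyl]-3-chloroprop-2-enoic acid F5; the alkene geometry is not critical for what follows. Oxalyl chloride converts it into (Z)-3-[3-(benzyloxy)-2,4,5-trimethoxyphenyl]-3-chloroprop-2-enoyl chloride F6. C-acylation of the magnesium enolate of 11 (MgCl2, pyridine, CH2Cl2) gives methyl (Z)-5-[3-(benzyloxy)-2,4,5-trimethoxyphenyl]-5-chloro-2-(methoxyacetyl)-3-oxopent-4-enoate F7. K2CO3 in MeCN then closes the ring by attack of the enol oxygen on the chlorine-bearing carbon and loss of chloride, giving 13.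

3. Step 5 (coupling with propiolic acid). Oxidative addition of the electron-rich, ortho-substituted iodide may be slow, and the propiolate may decarboxylate under palladium and base to give terminal or diaryl alkynes. The fallback separates C–C coupling from carboxylation; it sets out from iodide 7 and returns at 9. Sonogashira coupling of 7 with ethynyltrimethylsilane (PdCl2(PPh3)2, CuI, Et3N, 50 °C) should give {[3-(benzyloxy)-2,4,5-trimethoxyphenyl]ethynyl}trimethylsilane F8. K2CO3 in MeOH removes the silyl group to give 3-(benzyloxy)-1-ethynyl-2,4,5-trimethoxybenzene F9. Deprotonation with n-BuLi in THF at −78 °C and quenching with CO2 gives acid 9.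

**Further compounds**
F1 | step 8 | 3-(benzyloxy)-2,4,5-trimethoxybenzoic acid | OC(=O)c1cc(OC)c(OC)c(OCc2ccccc2)c1OC
F2 | step 8 | 3-(benzyloxy)-2,4,5-trimethoxybenzoyl chloride | ClC(=O)c1cc(OC)c(OC)c(OCc2ccccc2)c1OC
F3 | step 8 | 2-acetyl-3,4,5,6-tetramethoxyphenyl 3-(benzyloxy)-2,4,5-trimethoxybenzoate | CC(=O)c1c(OC)c(OC)c(OC)c(OC)c1OC(=O)c1cc(OC)c(OC)c(OCc2ccccc2)c1OC
F4 | step 8 | 1-[3-(benzyloxy)-2,4,5-trimethoxyphenyl]-3-(2-hydroxy-3,4,5,6-tetramethoxyphenyl)propane-1,3-dione | COc1cc(C(=O)CC(=O)c2c(O)c(OC)c(OC)c(OC)c2OC)c(OC)c(OCc2ccccc2)c1OC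
F5 | step 7 | (Z)-3-[3-(benzyloxy)-2,4,5-trimethoxyphenyl]-3-chloroprop-2-enoic acid | OC(=O)/C=C(\Cl)c1cc(OC)c(OC)c(OCc2ccccc2)c1OC
F6 | step 7 | (Z)-3-[3-(benzyloxy)-2,4,5-trimethoxyphenyl]-3-chloroprop-2-enoyl chloride | ClC(=O)/C=C(\Cl)c1cc(OC)c(OC)c(OCc2ccccc2)c1OC
F7 | step 7 | methyl (Z)-5-[3-(benzyloxy)-2,4,5-trimethoxyphenyl]-5-chloro-2-(methoxyacetyl)-3-oxopent-4-enoate | COCC(=O)C(C(=O)OC)C(=O)/C=C(\Cl)c1cc(OC)c(OC)c(OCc2ccccc2)c1OC
F8 | step 5 | {[3-(benzyloxy)-2,4,5-trimethoxyphenyl]ethynyl}trimethylsilane | C[Si](C)(C)C#Cc1cc(OC)c(OC)c(OCc2ccccc2)c1OC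
F9 | step 5 | 3-(benzyloxy)-1-ethynyl-2,4,5-trimethoxybenzene | C#Cc1cc(OC)c(OC)c(OCc2ccccc2)c1OC
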